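Locants used throughout: the core of target **14** is numbered as a 2-oxabicyclo[4.2.0]oct-4-en-3-one (C1 = O-bearing ring-fusion carbon with the 2-phenylethyl group, O2, C3 = lactone C=O, C4, C5 = C–OMe, C6 = second ring-fusion carbon, C7 = C–Ph, C8 = carbon bearing the pyranone). Atoms of the 4-methoxy-2-oxo-2H-pyran-6-yl substituent are primed.

## The problem

1. Target **14** is a cyclobutane (C1, C6, C7, C8) cis-fused to a 4-methoxy-5,6-dihydro-2-pyranone, with a 2-phenylethyl group at C1, phenyl at C7 and a 4-methoxy-2-pyranon-6-yl ring at C8.
2. Formally it is the head-to-tail [2+2] adduct of the C5=C6 bond of one kavalactone and the styryl bond of another, so connectivity alone demands a crossed, regiodefined union of two alkenes that can each also dimerize.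
3. There are four contiguous stereocentres, one of them (C1) fully substituted. C1 and C6 are tied cis by the lactone, so the open questions are C7 and C8 relative to that ring, and the absolute configuration (1R,6S,7S,8S).
4. Phenyl at C7 lies on the concave face (cis to O2 and C5) and the pyranonyl group at C8 on the convex face, trans to phenyl. The concave phenyl is the contra-steric element, and there is no resident stereocentre, hydroxyl or chelating group to direct a catalyst.
5. Two fragilities rule out much standard chemistry. O2 is a tertiary acyloxy (vinylogous carbonate) leaving group β to the acidic C8–H and to C6–H, so a carbanion at C8 or C6 opens the lactone by E1cB elimination. A free C1–OH next to a carbonyl-bearing ring carbon would cleave the four-membered ring by retro-aldol (de Mayo) fragmentation.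
6. The lactone should therefore be intact from the moment the cyclobutane exists, and no enolate should ever be formed on the ring; both pyranone rings are also photoactive and electrophilic.
7. The feature that opens the plan: at C7 and at C8 exactly one substituent sits on the convex face (H at C7, the pyranone carbon C6′ at C8) and the two are cis. The target is thus the syn adduct of H and pyranonyl to the convex face of a 7-phenyl C7=C8 cyclobutene.
8. That cyclobutene (ring atoms C1, C6, C7, C8) is the [2+2] adduct of the C5=C6 bond of the flat, achiral pyranone **3** and the triple bond of phenylacetylene **4**; the key step uses this.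

## Retrosynthesis

**Cut 1, C8–C6′ (cyclobutane to pyranone).** Target **14** is divided into the cyclobutyl trifluoroborate **8** and 6-chloro-4-methoxy-2H-pyran-2-one **13**. This cut is preferred to cutting two ring bonds at once (Alternative 1) because it removes the group that makes C8–H acidic, and because the configuration wanted at C8 (pyranonyl convex, trans to phenyl) is the one a radical or organometallic coupling delivers whatever the configuration of its precursor. The precursor has one heteroaryl ring fewer and no acidic ring C–H. The forward reaction must be an sp3–sp2 coupling that never makes a carbanion β to O2.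

**Cut 2, C8–B and C7–H.** Salt **8** is the product of cis addition of H–B to the C7=C8 bond of cyclobutene **5**. This is preferred to hydrogenating a cyclobutene that already carries the pyranone at C8: that would put phenyl and pyranonyl both on the concave face and require a base-mediated epimerization at C8, which is exactly the E1cB situation. A direct palladium-catalysed hydro-heteroarylation is also avoided, because zerovalent palladium would ionize the tertiary allylic C1–O2 bond of **5**. Two stereocentres disappear. The forward reaction must add from the convex face only, place boron on the non-benzylic carbon, and, since **5** is racemic, take one enantiomer. A chiral monoalkylborane does all three.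

**Cut 3, C1–C8 and C6–C7.** Cyclobutene **5** is the [2+2] photoadduct of pyranone **3** (through its C5=C6 bond) and phenylacetylene **4**. An alkyne is preferred to a styrene-type alkene because the alkyne product has no C7/C8 stereochemistry to get wrong; the contra-steric C7 centre is postponed to a step where the bicyclic shape decides it. The alkyne's C–H end also fixes the regiochemistry. The precursors are a flat pyranone and a commodity alkyne. The forward reaction must react at C5=C6 of **3**, bond the CH terminus to pyranone C6, and close a four-membered and not a bridged ring.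

**Cut 4, side chain of 3.** Pyranone **3** comes from lateral benzylation of commercial 4-methoxy-6-methyl-2H-pyran-2-one **1** with benzyl bromide **2**. This is shorter than building the ring from a β-keto ester and uses the known acidity of the 6-methyl group.

**Cut 5, coupling partner 13.** Chloropyranone **13** comes by O-methylation of 6-chloro-4-hydroxy-2H-pyran-2-one **12**, itself the self-condensation, hydrolysis and decarboxylation product of malonyl dichloride **9**. A 6-halide is chosen because C6 of a 2-pyranone is a vinylogous acyl position and adds readily to low-valent nickel.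

## Roads not taken

Alternative 1: Cut C1–C8 and C6–C7 together, i.e. the biomimetic crossed [2+2] photocycloaddition of desmethoxyyangonin A1 with pyranone **3**, the route most chemists would draw first, giving **14** in one step. It must win four selections at once with nothing in either partner to enforce them: crossed over homo-dimerization (A1 absorbs at longer wavelength, isomerizes E/Z and dimerizes), head-to-tail over head-to-head, phenyl-concave over phenyl-convex approach (the needed adduct is the more crowded one), and one enantiomer over the other. The chosen plan separates these: regiochemistry is set by the alkyne C–H end, C7 by the shape of a bicyclic cyclobutene, C8 by a stereoconvergent coupling and the absolute configuration by a chiral borane. The price is three more steps.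

Alternative 2: Take all four ring carbons from one ring. C1, C6, C7, C8 with C5 and O2 are seen as a valence isomer of 4-phenyl-6-(2-phenylethyl)-2H-pyran-2-one A2, whose 4π photocyclization would give the bicyclic β-lactone A3 with C1 and C6 set and no regiochemical question; convex-face chemistry on its cyclobutene would follow as in the chosen plan. It was set aside because the β-lactone carbonyl of A3 must then be extended by two carbons into the six-membered lactone. Every way of doing so passes through a free tertiary cyclobutanol(ate) β to a carbonyl, the retro-aldol substrate named above. A3 is also a tertiary, phenyl-conjugated allylic carboxylate prone to ionization, and racemic without a handle. The chosen plan has the six-membered lactone in place before the four-membered ring is made.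

Alternative 3: Cut only C1–C6, which opens the ring to a 1,5-dicarbonyl compound. Keto ester A6, the conjugate adduct of ketone A4 to dienoate A5, could be made enantioselectively by organocatalysis. A Norrish–Yang photocyclization (γ-hydrogen abstraction from C6 by the excited C1 ketone, then 1,4-biradical closure) and lactonization would then give **14**. The appeal is a catalytic origin of the absolute configuration. However, the 1,4-biradical has the C7–C8 bond ideally placed for Norrish type 2 cleavage into a pyranone-conjugated enol and a dienoate, so fragmentation (a retro-Michael reaction) should dominate. C1 and C6 would also form without control, and C8–H of A6 epimerizes freely. The chosen plan makes both ring bonds in a cycloaddition that cannot fragment in this way.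

Key step: step 2

Assumption (chemistry): isopinocampheylborane made from (1R,5R)-(+)-α-pinene is taken to prefer the same enantioface of the 1-phenylcyclobutene unit of **5** as it does with 1-phenylcyclopentene, which makes (1S,6S)-**5** the fast-reacting enantiomer; if a trial shows the opposite sense, the reagent from (−)-α-pinene is used with no other change.

Remark: **5** is formed and used as the racemate (its (1S,6S) enantiomer is drawn). Descriptors change between **5**, **8** and **14** only because boron ranks below carbon; no centre is inverted.

## Route

Step 1
Reactants: 1 4-methoxy-6-methyl-2H-pyran-2-one; 2 benzyl bromide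
Product: 3 4-methoxy-6-(2-phenylethyl)-2H-pyran-2-one
Conditions: LDA (1.05 equiv), THF, −78 °C; then 2, DMPU, −78 to −30 °C
Reagents that add atoms: none
Why: Deprotonation of the 6-methyl group gives the vinylogous (extended) lithium enolate, which is alkylated at the exocyclic carbon; this lateral alkylation of 4-methoxy-6-methyl-2-pyranone is the standard entry to 6-alkyl kavalactone precursors.

Step 2
Reactants: 3 4-methoxy-6-(2-phenylethyl)-2H-pyran-2-one; 4 phenylacetylene
Product: 5 rac-(1S,6S)-5-methoxy-7-phenyl-1-(2-phenylethyl)-2-oxabicyclo[4.2.0]octa-4,7-dien-3-one
Conditions: thioxanthen-9-one (10 mol %), 4 (10 equiv), degassed MeCN (0.02 M), 405 nm LEDs, 20 °C, flow; partial conversion, 3 recovered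
Reagents that add atoms: none
Why: Proposed new method: triplet energy transfer from thioxanthen-9-one (about 65 kcal/mol) excites only pyranone 3 (phenylacetylene, about 72 kcal/mol, is not sensitized), and the pyranone triplet has one spin centre localized at its alkoxy-substituted C6 and the other delocalized over C5 to C3 next to the carbonyl. The localized C6 end forms the first bond to the unsubstituted alkyne carbon, which is the less hindered terminus and leaves a phenyl-stabilized vinyl radical; after intersystem crossing the 1,4-biradical closes between pyranone C5 and the phenyl-bearing carbon. The closest known reaction types are the sensitized [2+2] photocycloaddition of 2-pyranones with alkenes at C5=C6, the [2+2] photocycloaddition of 2-pyridones with alkynes at the same bond, and enone–alkyne photocycloadditions to cyclobutenes. One ring is closed, the four-membered one, by a stepwise (biradical) [2+2] cycloaddition: first bond C1–C8, ring closure C6–C7 (bicyclic locants); the lactone ring is not touched. The two new stereocentres C1 and C6 arise together and can only be cis, because a trans-fused bicyclo[4.2.0]octa-4,7-diene is not accessible; the product is racemic and its absolute configuration is selected in step 3. The step needs site selectivity (C5=C6 and not C3=C4), periselectivity ([2+2] and not bridging from C6 to C3, which would end in loss of CO2 and an arene) and regioselectivity (alkyne CH to pyranone C6): all three follow from the first bond being made at C6, the only radical end not stabilized by the carbonyl, to the sterically free CH terminus, and the second bond at the nearer end (C5) of the allyl-type radical. Excess alkyne and high dilution are used to outrun dimerization of 3, and the run is stopped at partial conversion because the styrene-type chromophore of 5 can itself accept triplet energy.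

Step 3
Reactants: 5 rac-(1S,6S)-5-methoxy-7-phenyl-1-(2-phenylethyl)-2-oxabicyclo[4.2.0]octa-4,7-dien-3-one
Product: 8 potassium trifluoro[(1S,6R,7R,8R)-5-methoxy-3-oxo-7-phenyl-1-(2-phenylethyl)-2-oxabicyclo[4.2.0]oct-4-en-8-yl]borate, via isopinocampheyl(bicyclooctenyl)borane 6 (not isolated), via diethyl bicyclooctenylboronate 7 (not isolated)
Conditions: IpcBH2 from (+)-α-pinene (0.5 equiv; liberated from (IpcBH2)2·TMEDA by BF3·OEt2, filtered), THF, −25 °C; CH3CHO (excess), 0 to 25 °C; KHF2, MeOH/H2O, 25 °C; salt crystallized from acetone/Et2O, unreacted (1R,6R)-5 and α-pinene stay in the ether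
Reagents that add atoms: isopinocampheylborane, B[C@H]1[C@H](C)[C@H]2C[C@@H](C1)C2(C)C; potassium hydrogen difluoride, [K+].[F-].F; acetaldehyde, CC=O (its atoms are the ethoxy groups of 7 and leave again as ethanol)
Why: Hydroboration of a 1-arylcycloalkene places boron on the non-benzylic carbon and adds H and B cis; on 5 only the convex face (that of C6–H and the C1 side chain) is open, so H enters C7 and boron C8 from that face, which puts phenyl on the concave face and boron trans to it. Asymmetric hydroboration with isopinocampheylborane is known for 1-phenylcycloalkenes; the enantioface it prefers is the open convex face of (1S,6S)-5 but the blocked concave face of (1R,6R)-5, so half an equivalent should effect a kinetic resolution of the racemic alkene, with crystallization of the salt to raise the enantiomeric purity. Acetaldehyde then removes the isopinocampheyl group as α-pinene and KHF2 gives the salt; boron and O2 are trans on a four-membered ring and the lactone carbonyl cannot reach boron, which should hold back β-elimination.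

Step 4
Reactants: 9 malonyl dichloride (two molecules)
Product: 12 6-chloro-4-hydroxy-2H-pyran-2-one, via 6-chloro-4-hydroxy-2-oxo-2H-pyran-3-carbonyl chloride 10 (not isolated), via 6-chloro-4-hydroxy-2-oxo-2H-pyran-3-carboxylic acid 11 (not isolated)
Conditions: neat, 25 to 40 °C (HCl vented); then H2O, acetone, 50 °C
Reagents that add atoms: water, O (its oxygen enters 11 and leaves with the CO2; only hydrogen stays in 12)
Why: Malonyl dichloride self-condenses through chlorocarbonylketene to the 3-chlorocarbonyl pyranone; water hydrolyses the acid chloride to a vinylogous β-keto acid that decarboxylates on warming (known malonyl chloride chemistry).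

Step 5
Reactants: 12 6-chloro-4-hydroxy-2H-pyran-2-one
Product: 13 6-chloro-4-methoxy-2H-pyran-2-one
Conditions: Me2SO4, K2CO3, acetone, 56 °C
Reagents that add atoms: dimethyl sulfate, COS(=O)(=O)OC
Why: O-Methylation of the acidic 4-hydroxy-2-pyranone (a vinylogous acid) with dimethyl sulfate and K2CO3 is the standard route to 4-methoxy-2-pyranones; the pyranone oxyanion is deactivated toward substitution at C6, so the chloride should survive.

Step 6
Reactants: 8 potassium trifluoro[(1S,6R,7R,8R)-5-methoxy-3-oxo-7-phenyl-1-(2-phenylethyl)-2-oxabicyclo[4.2.0]oct-4-en-8-yl]borate; 13 6-chloro-4-methoxy-2H-pyran-2-one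
Product: 14 (1R,6S,7S,8S)-5-methoxy-8-(4-methoxy-2-oxo-2H-pyran-6-yl)-7-phenyl-1-(2-phenylethyl)-2-oxabicyclo[4.2.0]oct-4-en-3-one
Conditions: [Ir{dF(CF3)ppy}2(bpy)]PF6 (2 mol %), NiCl2(dme) (5 mol %), 4,4′-di-tert-butyl-2,2′-bipyridine (5 mol %), 2,6-lutidine, 1,4-dioxane, 450 nm LEDs, 25 °C
Reagents that add atoms: none
Why: Photoredox/nickel dual-catalytic cross-coupling of a secondary alkyltrifluoroborate with an activated alkenyl chloride: one-electron oxidation of 8 gives the C8 cyclobutyl radical (its ring bonds lie in the nodal plane of the radical orbital, so ring opening is slow), nickel captures it after inserting into the C6′–Cl bond of 13, and reductive elimination forms C8–C6′. The new bond is made on the convex face, trans to the C7 phenyl, whichever face the radical came from (stereoconvergent at C8, here equal to retention); no enolate or strong base is involved, so C1–O2, C6 and C7 are untouched.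

## Compound list

1 | 4-methoxy-6-methyl-2H-pyran-2-one | COC1=CC(=O)OC(C)=C1 | starting material
2 | benzyl bromide | BrCc1ccccc1 | starting material
3 | 4-methoxy-6-(2-phenylethyl)-2H-pyran-2-one | COC1=CC(=O)OC(CCc2ccccc2)=C1 | intermediate
4 | phenylacetylene (ethynylbenzene) | C#Cc1ccccc1 | starting material
5 | rac-(1S,6S)-5-methoxy-7-phenyl-1-(2-phenylethyl)-2-oxabicyclo[4.2.0]octa-4,7-dien-3-one (racemate, (1S,6S) enantiomer drawn) | COC1=CC(=O)O[C@]2(CCc3ccccc3)[C@H]1C(c1ccccc1)=C2 | intermediate
6 | [(1S,6R,7R,8R)-5-methoxy-3-oxo-7-phenyl-1-(2-phenylethyl)-2-oxabicyclo[4.2.0]oct-4-en-8-yl][(1R,2S,3R,5R)-2,6,6-trimethylbicyclo[3.1.1]heptan-3-yl]borane | COC1=CC(=O)O[C@]2(CCc3ccccc3)[C@H]1[C@H](c1ccccc1)[C@H]2B[C@H]1[C@H](C)[C@H]2C[C@@H](C1)C2(C)C | intermediate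
7 | diethyl [(1S,6R,7R,8R)-5-methoxy-3-oxo-7-phenyl-1-(2-phenylethyl)-2-oxabicyclo[4.2.0]oct-4-en-8-yl]boronate | COC1=CC(=O)O[C@]2(CCc3ccccc3)[C@H]1[C@H](c1ccccc1)[C@H]2B(OCC)OCC | intermediate
8 | potassium trifluoro[(1S,6R,7R,8R)-5-methoxy-3-oxo-7-phenyl-1-(2-phenylethyl)-2-oxabicyclo[4.2.0]oct-4-en-8-yl]borate | COC1=CC(=O)O[C@]2(CCc3ccccc3)[C@H]1[C@H](c1ccccc1)[C@H]2[B-](F)(F)F.[K+] | intermediate
9 | malonyl dichloride (propanedioyl dichloride) | ClC(=O)CC(Cl)=O | starting material
10 | 6-chloro-4-hydroxy-2-oxo-2H-pyran-3-carbonyl chloride | O=C(Cl)C1=C(O)C=C(Cl)OC1=O | intermediate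
11 | 6-chloro-4-hydroxy-2-oxo-2H-pyran-3-carboxylic acid | OC(=O)C1=C(O)C=C(Cl)OC1=O | intermediate
12 | 6-chloro-4-hydroxy-2H-pyran-2-one | OC1=CC(=O)OC(Cl)=C1 | intermediate
13 | 6-chloro-4-methoxy-2H-pyran-2-one | COC1=CC(=O)OC(Cl)=C1 | intermediate
14 | (1R,6S,7S,8S)-5-methoxy-8-(4-methoxy-2-oxo-2H-pyran-6-yl)-7-phenyl-1-(2-phenylethyl)-2-oxabicyclo[4.2.0]oct-4-en-3-one | COC1=CC(=O)O[C@]2(CCc3ccccc3)[C@H]1[C@H](c1ccccc1)[C@H]2c1cc(OC)cc(=O)o1 | target

## Step count and uncertain steps

Total: 6 steps. Longest linear sequence: 4 steps (steps 1, 2, 3, 6 from **1**); steps 4 and 5 make the coupling partner.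

**Step 2 (key step, proposed new method).** What may go wrong: the first bond may form from pyranone C3 instead of C6, giving cycloaddition across C3=C4 or a bridged adduct that loses CO2 to an arene. Pyranone **3** may photodimerize. The styrene-type chromophore of **5** may undergo secondary sensitized reactions, eroding the product as conversion rises. Fallback (known chemistry), from **3** back to the route at **8**, replacing steps 2 and 3: a sensitized [2+2] photocycloaddition at C5=C6 with an alkene, the known mode for 2-pyranones. The alkene is the (+)-pinanediol ester of (E)-2-phenylethenylboronic acid, F1, made from the commercial boronic acid and (+)-pinanediol. The E geometry gives phenyl and boron trans; the chiral diol turns the two enantiomeric series into diastereomers. The isomer with phenyl on the concave face, pinanediol (1S,6R,7R,8R)-boronate F2, is separated from the others and converted with KHF2 into **8**. The price is loss of the shape-based control of C7.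

**Step 3.** What may go wrong: too small a rate difference between the two enantiomers of **5** toward the chiral borane; some boron delivery to the benzylic carbon; slow β-elimination of boron and O2 that opens the lactone. Fallback, from **5** back at **8**: non-selective hydroboration with HBBr2·SMe2 and hydrolysis to the racemic boronic acid F3, esterification with (+)-pinanediol, separation of the two diastereomeric boronates, and conversion of the (1S,6R,7R,8R) isomer F4 (identical in structure with F2) into **8** with KHF2. This replaces kinetic resolution by a separation of diastereomers.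

**Step 6.** What may go wrong: slow insertion of nickel into the C6′–Cl bond; β-hydride loss from the nickel alkyl toward C7, regenerating a cyclobutene; protodeboronation; energy or electron transfer from the photocatalyst to the pyranone. Fallback, from **8** back at **14**, changing from attaching a finished pyranone to building it: nickel/photoredox acylation of **8** with (2,2-dimethyl-4-oxo-4H-1,3-dioxin-6-yl)acetic acid F5 (from 2,2,6-trimethyl-4H-1,3-dioxin-4-one, LDA, CO2), activated in the flask by dimethyl dicarbonate, gives ketone F6. Heating F6 in toluene at 110 °C expels acetone, and the acylketene is trapped by the enol oxygen of the C8 ketone to give the 4-hydroxy-2-pyranone F7. Methylation with TMSCHN2 gives **14**. No base acts on the ring at any point.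

## Further compounds

F1 | step 2 | (3aS,4S,6S,7aR)-3a,5,5-trimethyl-2-[(E)-2-phenylethenyl]hexahydro-4,6-methano-1,3,2-benzodioxaborole ((+)-pinanediol (E)-styrylboronate) | c1ccccc1/C=C/B1O[C@@H]2C[C@@H]3C[C@@H](C3(C)C)[C@]2(C)O1
F2 | step 2 | (1S,6R,7R,8R)-5-methoxy-7-phenyl-1-(2-phenylethyl)-8-[(3aS,4S,6S,7aR)-3a,5,5-trimethylhexahydro-4,6-methano-1,3,2-benzodioxaborol-2-yl]-2-oxabicyclo[4.2.0]oct-4-en-3-one | COC1=CC(=O)O[C@]2(CCc3ccccc3)[C@H]1[C@H](c1ccccc1)[C@H]2B1O[C@@H]2C[C@@H]3C[C@@H](C3(C)C)[C@]2(C)O1
F3 | step 3 | rac-[(1S,6R,7R,8R)-5-methoxy-3-oxo-7-phenyl-1-(2-phenylethyl)-2-oxabicyclo[4.2.0]oct-4-en-8-yl]boronic acid (racemate, one enantiomer drawn) | COC1=CC(=O)O[C@]2(CCc3ccccc3)[C@H]1[C@H](c1ccccc1)[C@H]2B(O)O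
F4 | step 3 | (1S,6R,7R,8R)-5-methoxy-7-phenyl-1-(2-phenylethyl)-8-[(3aS,4S,6S,7aR)-3a,5,5-trimethylhexahydro-4,6-methano-1,3,2-benzodioxaborol-2-yl]-2-oxabicyclo[4.2.0]oct-4-en-3-one | COC1=CC(=O)O[C@]2(CCc3ccccc3)[C@H]1[C@H](c1ccccc1)[C@H]2B1O[C@@H]2C[C@@H]3C[C@@H](C3(C)C)[C@]2(C)O1
F5 | step 6 | (2,2-dimethyl-4-oxo-4H-1,3-dioxin-6-yl)acetic acid | CC1(C)OC(CC(O)=O)=CC(=O)O1
F6 | step 6 | (1R,6S,7S,8R)-8-[(2,2-dimethyl-4-oxo-4H-1,3-dioxin-6-yl)acetyl]-5-methoxy-7-phenyl-1-(2-phenylethyl)-2-oxabicyclo[4.2.0]oct-4-en-3-one | COC1=CC(=O)O[C@]2(CCc3ccccc3)[C@H]1[C@H](c1ccccc1)[C@H]2C(=O)CC1=CC(=O)OC(C)(C)O1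
F7 | step 6 | (1R,6S,7S,8S)-8-(4-hydroxy-2-oxo-2H-pyran-6-yl)-5-methoxy-7-phenyl-1-(2-phenylethyl)-2-oxabicyclo[4.2.0]oct-4-en-3-one | COC1=CC(=O)O[C@]2(CCc3ccccc3)[C@H]1[C@H](c1ccccc1)[C@H]2c1cc(O)cc(=O)o1
A1 | alternative 1 | 4-methoxy-6-[(E)-2-phenylethenyl]-2H-pyran-2-one (desmethoxyyangonin) | COC1=CC(=O)OC(/C=C/c2ccccc2)=C1
A2 | alternative 2 | 4-phenyl-6-(2-phenylethyl)-2H-pyran-2-one | O=C1C=C(c2ccccc2)C=C(CCc2ccccc2)O1
A3 | alternative 2 | (1S,4R)-5-phenyl-1-(2-phenylethyl)-2-oxabicyclo[2.2.0]hex-5-en-3-one (would form as the racemate; enantiomer matching 14 drawn) | O=C1O[C@@]2(CCc3ccccc3)C=C(c3ccccc3)[C@@H]12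
A4 | alternative 3 | 4-methoxy-6-(2-oxo-4-phenylbutyl)-2H-pyran-2-one | COC1=CC(=O)OC(CC(=O)CCc2ccccc2)=C1
A5 | alternative 3 | methyl (2E,4E)-3-methoxy-5-phenylpenta-2,4-dienoate | COC(=O)/C=C(OC)\C=C\c1ccccc1
A6 | alternative 3 | methyl (2E,5S,6S)-3-methoxy-6-(4-methoxy-2-oxo-2H-pyran-6-yl)-7-oxo-5,9-diphenylnon-2-enoate | COC(=O)/C=C(OC)\C[C@H](c1ccccc1)[C@H](C(=O)CCc1ccccc1)c1cc(OC)cc(=O)o1
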